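**Plan**

1. Retrosynthesis: the nine aryl O–CH3 bonds are cut last and the C6–vinyl bond of the 4-hydroxystyryl arm before them (aryl bromide plus E-alkenylboronate). O1–C2 (ring A unit) and O1′–C2′ (ring B unit) are then opened with insertion of a carboxyl carbon, so that each trans-2,3-diaryl-dihydrobenzofuran becomes a 3,4-diaryl-dihydrocoumarin.
2. Each dihydrocoumarin is cut at its C–C bond (C2′–C3′, then C2–C3) and at the lactone O–acyl bond, giving an arylacetic acid and an o-quinone methide. The enabling feature: in the ring-B benzofuran (O1′, C2′, C3′; its C7′ is bonded to C2 of the styryl-bearing unit) C3′ is a diarylmethine carbon ortho to the phenolic O1′, hence a latent o-quinone methide terminus. C2′ bears the 2,4-dioxygenated aryl, so its benzylic carbon can arrive as an arylacetic acid enolate and later lose the carboxyl carbon through a stabilised cation.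
3. Forward: ring-B sulfone → ring-B lactone (C2′–C3′ bond and lactone ring) → acetic acid arm at C7′ → ring-A lactone (C2–C3 bond) → one operation that contracts both lactones to the two dihydrobenzofurans → styryl coupling → demethylation.
4. Stereochemistry: C3′ and C3 come from the chiral isothiourea (same enantiomer twice); C2′ and C2 from trans-selective closure of benzylic cations next to these centres; the E alkene from the boronate.

Key step: step 4

Remark: (2R,3S)-HyperBTM is assumed to deliver the (4S) lactone series with these methides; should a test run show the opposite sense, its enantiomer is used in steps 4 and 10.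

**Route**

Step 1
Reactants: 1 2-bromo-5-methoxyphenol
Product: 2 3-bromo-2-hydroxy-6-methoxybenzaldehyde
Conditions: MgCl2, Et3N, (CH2O)n, THF, reflux; 1 M HCl work-up
Reagents that add atoms: paraformaldehyde (formaldehyde), C=O
Why: Magnesium-mediated ortho-formylation of a phenol (Casnati–Skattebøl reaction), in which the magnesium phenoxide delivers formaldehyde to the only free ortho carbon, the one between OH and OMe, and a second formaldehyde oxidises the benzylic alkoxide to the aldehyde; aryl bromides are tolerated.

Step 2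
Reactants: 2 3-bromo-2-hydroxy-6-methoxybenzaldehyde; 3 3,5-dimethoxyphenylmagnesium chloride
Product: 4 rac-6-bromo-2-[(3,5-dimethoxyphenyl)(hydroxy)methyl]-3-methoxyphenol
Conditions: 3 (2.5 equiv), THF, −20 °C → 0 °C; aq NH4Cl
Reagents that add atoms: none
Why: Grignard addition to the aldehyde, the first equivalent only deprotonating the phenol and the aryl bromide not exchanging at this temperature; the carbinol centre may be racemic because it is erased in step 4.

Step 3
Reactants: 4 rac-6-bromo-2-[(3,5-dimethoxyphenyl)(hydroxy)methyl]-3-methoxyphenol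
Product: 5 rac-6-bromo-2-[(3,5-dimethoxyphenyl)(4-methylbenzenesulfonyl)methyl]-3-methoxyphenol
Conditions: p-TolSO2H (1.5 equiv, freshly liberated from its sodium salt), CH2Cl2, rt
Reagents that add atoms: p-toluenesulfinic acid, Cc1ccc(S(=O)O)cc1
Why: Acid-promoted SN1 substitution of the ortho-hydroxybenzhydrol by sulfinate (S-alkylation through the benzhydryl cation/o-quinone methide), the usual entry to bench-stable methide precursors.

Step 4
Reactants: 5 rac-6-bromo-2-[(3,5-dimethoxyphenyl)(4-methylbenzenesulfonyl)methyl]-3-methoxyphenol; 6 2,4-dimethoxyphenylacetic acid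
Product: 9 (3S,4S)-8-bromo-3-(2,4-dimethoxyphenyl)-4-(3,5-dimethoxyphenyl)-5-methoxychroman-2-one (trans), via pivalic mixed anhydride 7 (not isolated), via ring-B o-quinone methide 8 (not isolated)
Conditions: 6 (1.5 equiv), t-BuCOCl, iPr2NEt, CH2Cl2, 0 °C; then (2R,3S)-HyperBTM (10 mol %), 5, iPr2NEt, −20 °C → rt
Reagents that add atoms: none
Why: Pivalic mixed anhydride 7 acylates the isothiourea and iPr2NEt turns the acyl ammonium ion into the (Z)-ammonium enolate, held coplanar by the 1,5-O···S contact, while the same base ionises the acidified ortho-bromophenol 5 and expels p-toluenesulfinate to give methide 8; the enolate carbon then adds to the exocyclic methide carbon (the future C2′–C3′ bond), ring B rearomatises, and the phenoxide is acylated by the acyl ammonium carbon, which releases the catalyst. The closest known reaction type is the isothiourea- or carbene-catalysed formal [4+2] annulation (Michael addition–lactonisation) of arylacetic acid-derived enolates with o-quinone methides generated in situ from 2-(sulfonylalkyl)phenols, which gives 3,4-disubstituted dihydrocoumarins. The only ring formed, the six-membered lactone, closes second, by 6-exo-trig O-acylation of the phenoxide. C4 (the future C3′) is set by the catalyst: its C2 phenyl group shields one enolate face, and the open transition state that keeps the two aryl groups anti relays this to one face of the methide, whose geometry is fixed by the flanking methoxy group; C3 follows as trans and is sacrificial, being epimerisable and excised in step 11. The step needs enantiofacial control at the methide carbon and C- rather than O-acylation; compound 5 secures this because it has a single free phenol (one methide only, every other oxygen being a methyl ether), and the ortho bromine makes sulfinate loss fast so that little phenoxide is left to intercept the anhydride.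

Step 5
Reactants: 9 (3S,4S)-8-bromo-3-(2,4-dimethoxyphenyl)-4-(3,5-dimethoxyphenyl)-5-methoxychroman-2-one
Product: 10 tert-butyl 2-[(3S,4S)-3-(2,4-dimethoxyphenyl)-4-(3,5-dimethoxyphenyl)-5-methoxy-2-oxochroman-8-yl]acetate
Conditions: BrZnCH2CO2tBu (2 equiv), Pd2(dba)3 (2.5 mol %), XPhos (10 mol %), THF, 50 °C
Reagents that add atoms: tert-butyl 2-(bromozincio)acetate (Reformatsky reagent), CC(C)(C)OC(=O)C[Zn]Br
Why: Palladium-catalysed α-arylation of an ester through its zinc (Reformatsky) enolate, a Negishi-type coupling; the weakly basic zinc enolate spares the aryl lactone, and any epimerisation at C3 is without consequence.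

Step 6
Reactants: 10 tert-butyl 2-[(3S,4S)-3-(2,4-dimethoxyphenyl)-4-(3,5-dimethoxyphenyl)-5-methoxy-2-oxochroman-8-yl]acetate
Product: 11 2-[(3S,4S)-3-(2,4-dimethoxyphenyl)-4-(3,5-dimethoxyphenyl)-5-methoxy-2-oxochroman-8-yl]acetic acid
Conditions: TFA, Et3SiH (3 equiv), CH2Cl2, 0 °C → rt
Reagents that add atoms: none
Why: Acidolysis of the tert-butyl ester, the silane reducing the tert-butyl cation so that the dimethoxyarenes are not alkylated; the aryl lactone and the methyl ethers are stable to TFA.

Step 7
Reactants: 12 4-bromo-2,6-dimethoxybenzaldehyde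
Product: 13 4-bromo-2-hydroxy-6-methoxybenzaldehyde
Conditions: BCl3 (1.1 equiv), CH2Cl2, −78 °C → 0 °C; H2O
Reagents that add atoms: none
Why: Chelation-controlled mono-demethylation ortho to the formyl group by BCl3, the boron chelate formed after the first cleavage deactivating the second methoxy group.

Step 8
Reactants: 13 4-bromo-2-hydroxy-6-methoxybenzaldehyde; 3 3,5-dimethoxyphenylmagnesium chloride
Product: 14 rac-5-bromo-2-[(3,5-dimethoxyphenyl)(hydroxy)methyl]-3-methoxyphenol
Conditions: 3 (2.5 equiv), THF, −20 °C → 0 °C; aq NH4Cl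
Reagents that add atoms: none
Why: Grignard addition as in step 2, carbonyl addition being far faster than magnesium–bromine exchange; the carbinol centre is again erased later.

Step 9
Reactants: 14 rac-5-bromo-2-[(3,5-dimethoxyphenyl)(hydroxy)methyl]-3-methoxyphenol
Product: 15 rac-5-bromo-2-[(3,5-dimethoxyphenyl)(4-methylbenzenesulfonyl)methyl]-3-methoxyphenol
Conditions: p-TolSO2H (1.5 equiv), CH2Cl2, rt
Reagents that add atoms: p-toluenesulfinic acid, Cc1ccc(S(=O)O)cc1
Why: The same acid-promoted SN1 sulfinate substitution as in step 3, giving the ring-A methide precursor with the bromine para to the benzhydryl carbon.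

Step 10
Reactants: 11 2-[(3S,4S)-3-(2,4-dimethoxyphenyl)-4-(3,5-dimethoxyphenyl)-5-methoxy-2-oxochroman-8-yl]acetic acid; 15 rac-5-bromo-2-[(3,5-dimethoxyphenyl)(4-methylbenzenesulfonyl)methyl]-3-methoxyphenol
Product: 18 (3S,4S)-7-bromo-3-[(3S,4S)-3-(2,4-dimethoxyphenyl)-4-(3,5-dimethoxyphenyl)-5-methoxy-2-oxochroman-8-yl]-4-(3,5-dimethoxyphenyl)-5-methoxychroman-2-one (bis-lactone), via pivalic mixed anhydride 16 (not isolated), via ring-A o-quinone methide 17 (not isolated)
Conditions: 11, t-BuCOCl, iPr2NEt, CH2Cl2, 0 °C; then (2R,3S)-HyperBTM (20 mol %), 15 (1.3 equiv), iPr2NEt, −20 °C → rt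
Reagents that add atoms: none
Why: The same isothiourea-catalysed ammonium-enolate/o-quinone methide [4+2] annulation as in step 4, now on an acid that carries the ring-B lactone; the catalyst shields one enolate face, so C4 of the new lactone (the future C3) should be set under catalyst control over the distant resident centres, its C3 is again sacrificial, and the electron-rich aryl lactone is too poor an acyl donor to engage the catalyst.

Step 11
Reactants: 18 bis-lactone
Product: 20 (2S,3S)-6-bromo-2-[(2S,3S)-2-(2,4-dimethoxyphenyl)-3-(3,5-dimethoxyphenyl)-4-methoxy-2,3-dihydro-1-benzofuran-7-yl]-3-(3,5-dimethoxyphenyl)-4-methoxy-2,3-dihydro-1-benzofuran, via seco-diacid dilithium salt 19 (not isolated)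
Conditions: LiOH·H2O (8 equiv), THF/H2O, rt; 1 M HCl to pH 8, freeze-dry; then Cu(OTf)2 (6 equiv), Li2CO3 (4 equiv), MeCN, 427 nm LED, rt, under Ar
Reagents that add atoms: none
Why: Saponification opens both aryl lactones; the lithium carboxylates bind divalent copper and, on irradiation, ligand-to-metal charge transfer releases CO2 and a benzylic radical that a second divalent copper oxidises to the cation (the known light-driven decarboxylative C–O coupling of arylacetic acids by radical–polar crossover). Each cation is stabilised by an ortho,para-dioxygenated aryl (2,4-dimethoxyphenyl at C2′, ring B at C2) and is captured 5-exo by the adjacent phenol anti to the aryl group at C3′ or C3, which should give the trans rings without touching C3′ and C3.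

Step 12
Reactants: 20 bis(dihydrobenzofuran) bromide; 21 (E)-2-(4-methoxyphenyl)ethenylboronic acid pinacol ester
Product: 22 (2S,3S)-2-[(2S,3S)-2-(2,4-dimethoxyphenyl)-3-(3,5-dimethoxyphenyl)-4-methoxy-2,3-dihydro-1-benzofuran-7-yl]-3-(3,5-dimethoxyphenyl)-4-methoxy-6-[(E)-2-(4-methoxyphenyl)ethenyl]-2,3-dihydro-1-benzofuran (gnetumontanin B nonamethyl ether)
Conditions: 21 (1.5 equiv), Pd(PPh3)4 (5 mol %), K2CO3, 1,4-dioxane/H2O, 85 °C
Reagents that add atoms: none
Why: Suzuki–Miyaura coupling of an unhindered aryl bromide with an (E)-alkenylboronate, which transfers the alkene geometry with retention under basic conditions that do not affect the benzylic ether rings.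

Step 13
Reactants: 22 gnetumontanin B nonamethyl ether
Product: 23 gnetumontanin B
Conditions: BBr3 (20 equiv), CH2Cl2, −78 °C → rt, dark; MeOH then H2O
Reagents that add atoms: none
Why: Lewis-acid cleavage of the nine aryl methyl ethers with BBr3, as practised on permethylated oligostilbenes; reversible ionisation of the benzylic O1–C2 and O1′–C2′ bonds can only return the more stable trans rings, and C3 and C3′ are not involved.

**Compound list**

1 | 2-bromo-5-methoxyphenol | COc1ccc(Br)c(O)c1 | starting material
2 | 3-bromo-2-hydroxy-6-methoxybenzaldehyde | COc1ccc(Br)c(O)c1C=O | intermediate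
3 | 3,5-dimethoxyphenylmagnesium chloride (THF solution) | COc1cc(OC)cc([Mg]Cl)c1 | starting material
4 | rac-6-bromo-2-[(3,5-dimethoxyphenyl)(hydroxy)methyl]-3-methoxyphenol | COc1ccc(Br)c(O)c1C(O)c1cc(OC)cc(OC)c1 | intermediate
5 | rac-6-bromo-2-[(3,5-dimethoxyphenyl)(4-methylbenzenesulfonyl)methyl]-3-methoxyphenol (ring-B methide precursor) | COc1ccc(Br)c(O)c1C(c1cc(OC)cc(OC)c1)S(=O)(=O)c1ccc(C)cc1 | intermediate
6 | 2,4-dimethoxyphenylacetic acid | COc1ccc(CC(=O)O)c(OC)c1 | starting material
7 | 2-(2,4-dimethoxyphenyl)acetic pivalic anhydride (not isolated) | COc1ccc(CC(=O)OC(=O)C(C)(C)C)c(OC)c1 | intermediate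
8 | 2-bromo-6-[(3,5-dimethoxyphenyl)methylidene]-5-methoxycyclohexa-2,4-dien-1-one, ring-B o-quinone methide (not isolated) | COC1=CC=C(Br)C(=O)C1=Cc1cc(OC)cc(OC)c1 | intermediate
9 | (3S,4S)-8-bromo-3-(2,4-dimethoxyphenyl)-4-(3,5-dimethoxyphenyl)-5-methoxychroman-2-one, trans | Brc1ccc(OC)c2c1OC(=O)[C@H](c1ccc(OC)cc1OC)[C@H]2c1cc(OC)cc(OC)c1 | intermediate
10 | tert-butyl 2-[(3S,4S)-3-(2,4-dimethoxyphenyl)-4-(3,5-dimethoxyphenyl)-5-methoxy-2-oxochroman-8-yl]acetate | CC(C)(C)OC(=O)Cc1ccc(OC)c2c1OC(=O)[C@H](c1ccc(OC)cc1OC)[C@H]2c1cc(OC)cc(OC)c1 | intermediate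
11 | 2-[(3S,4S)-3-(2,4-dimethoxyphenyl)-4-(3,5-dimethoxyphenyl)-5-methoxy-2-oxochroman-8-yl]acetic acid | OC(=O)Cc1ccc(OC)c2c1OC(=O)[C@H](c1ccc(OC)cc1OC)[C@H]2c1cc(OC)cc(OC)c1 | intermediate
12 | 4-bromo-2,6-dimethoxybenzaldehyde | COc1cc(Br)cc(OC)c1C=O | starting material
13 | 4-bromo-2-hydroxy-6-methoxybenzaldehyde | COc1cc(Br)cc(O)c1C=O | intermediate
14 | rac-5-bromo-2-[(3,5-dimethoxyphenyl)(hydroxy)methyl]-3-methoxyphenol | COc1cc(Br)cc(O)c1C(O)c1cc(OC)cc(OC)c1 | intermediate
15 | rac-5-bromo-2-[(3,5-dimethoxyphenyl)(4-methylbenzenesulfonyl)methyl]-3-methoxyphenol (ring-A methide precursor) | COc1cc(Br)cc(O)c1C(c1cc(OC)cc(OC)c1)S(=O)(=O)c1ccc(C)cc1 | intermediate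
16 | mixed pivalic anhydride of acid 11 (not isolated) | CC(C)(C)C(=O)OC(=O)Cc1ccc(OC)c2c1OC(=O)[C@H](c1ccc(OC)cc1OC)[C@H]2c1cc(OC)cc(OC)c1 | intermediate
17 | 3-bromo-6-[(3,5-dimethoxyphenyl)methylidene]-5-methoxycyclohexa-2,4-dien-1-one, ring-A o-quinone methide (not isolated) | COC1=CC(Br)=CC(=O)C1=Cc1cc(OC)cc(OC)c1 | intermediate
18 | (3S,4S)-7-bromo-3-[(3S,4S)-3-(2,4-dimethoxyphenyl)-4-(3,5-dimethoxyphenyl)-5-methoxy-2-oxochroman-8-yl]-4-(3,5-dimethoxyphenyl)-5-methoxychroman-2-one (bis-lactone, both lactones trans) | Brc1cc(OC)c2c(c1)OC(=O)[C@H](c1ccc(OC)c3c1OC(=O)[C@H](c1ccc(OC)cc1OC)[C@H]3c1cc(OC)cc(OC)c1)[C@H]2c1cc(OC)cc(OC)c1 | intermediate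
19 | dilithium salt of the seco-diacid formed by opening both lactone rings of 18 (two free phenols, two carboxylates; the diarylmethine centres of 18 unchanged; not isolated) | [Li+].[Li+].[O-]C(=O)[C@H](c1ccc(OC)c(c1O)[C@H](c1cc(OC)cc(OC)c1)[C@@H](c1ccc(OC)cc1OC)C([O-])=O)[C@H](c1c(O)cc(Br)cc1OC)c1cc(OC)cc(OC)c1 | intermediate
20 | (2S,3S)-6-bromo-2-[(2S,3S)-2-(2,4-dimethoxyphenyl)-3-(3,5-dimethoxyphenyl)-4-methoxy-2,3-dihydro-1-benzofuran-7-yl]-3-(3,5-dimethoxyphenyl)-4-methoxy-2,3-dihydro-1-benzofuran (both rings trans) | Brc1cc(OC)c2c(c1)O[C@H](c1ccc(OC)c3c1O[C@H](c1ccc(OC)cc1OC)[C@H]3c1cc(OC)cc(OC)c1)[C@H]2c1cc(OC)cc(OC)c1 | intermediate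
21 | (E)-2-(4-methoxyphenyl)ethenylboronic acid pinacol ester | COc1ccc(/C=C/B2OC(C)(C)C(C)(C)O2)cc1 | starting material
22 | gnetumontanin B nonamethyl ether, (2S,3S,2′S,3′S), E alkene | COc1ccc(/C=C/c2cc(OC)c3c(c2)O[C@H](c2ccc(OC)c4c2O[C@H](c2ccc(OC)cc2OC)[C@H]4c2cc(OC)cc(OC)c2)[C@H]3c2cc(OC)cc(OC)c2)cc1 | intermediate
23 | gnetumontanin B, (2S,3S,2′S,3′S), E alkene | Oc1ccc(/C=C/c2cc(O)c3c(c2)O[C@H](c2ccc(O)c4c2O[C@H](c2ccc(O)cc2O)[C@H]4c2cc(O)cc(O)c2)[C@H]3c2cc(O)cc(O)c2)cc1 | target

**Step count**

Total: 13 steps. Longest linear sequence: 10 steps (steps 1–6, then 10–13); steps 7–9 form the ring-A branch that joins at step 10.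

**Steps most likely to fail**

Step 11. What may go wrong: photoexcited divalent copper oxidises the free phenols or the methoxyarenes in competition with the carboxylate; the seco-acid relactonises on handling; or the benzylic cations lose H-3/H-3′ to give alkenes, which would erode the configuration at C3/C3′. The fallback sets out from bis-lactone 18 and returns at 20, and masks the phenols while the carboxyl groups are replaced by hydroxyl. Both lactones are opened with LiOH, the dried salt is treated with MOMCl/iPr2NEt, and the MOM esters are cleaved again with LiOH to give the bis(methoxymethyl ether) seco-diacid F1. The two acids are converted into Barton esters (N-hydroxypyridine-2-thione, DCC) and photolysed under O2 with t-BuSH, then reduced with P(OEt)3 (Barton decarboxylative hydroxylation), to give the bis-benzylic alcohol F2 as a mixture of carbinol epimers. HCl in MeOH/THF then removes the MOM groups and ionises the 2,4-dialkoxybenzylic alcohols, and the freed phenols close both trans rings (SN1 cyclodehydration) to 20.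

Step 10. What may go wrong: the mixed anhydride O-acylates the methide precursor; the hindered ortho-substituted arylacetyl group transfers slowly to the isothiourea; or the resident stereocentres and the catalyst are mismatched, giving poor facial selectivity. The fallback sets out from acid 11 and returns at 18, and changes the catalytic manifold from ammonium enolate to azolium enolate. Acid 11 is converted with carbonyldiimidazole into the acyl imidazole F3. A chiral aminoindanol-derived N-mesityl triazolium salt with Cs2CO3 in THF turns F3 into a carbene-bound enolate, which undergoes the known carbene-catalysed formal [4+2] annulation with the methide released from 15 by the same base, the phenoxide again closing the lactone.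

Step 13. What may go wrong: ninefold ether cleavage stays incomplete; the Lewis acid ionises the benzylic ring ethers with Friedel–Crafts capture; or the electron-rich stilbene suffers HBr addition or cationic oligomerisation. The fallback sets out from bromide 20 and returns at 23, and moves the demethylation ahead of the stilbene so that the alkene never meets the Lewis acid. BBr3 in CH2Cl2 converts 20 into the octaphenol bromide F4. A Mizoroki–Heck reaction with 4-acetoxystyrene (Pd(OAc)2, P(o-tol)3, Et3N, DMF, 100 °C) gives the (E)-4-acetoxystilbene F5, and K2CO3 in MeOH removes the acetate to give 23.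

**Further compounds**

F1 | step 11 | bis(methoxymethyl ether) of the seco-diacid from 18 | OC(=O)[C@H](c1ccc(OC)c(c1OCOC)[C@H](c1cc(OC)cc(OC)c1)[C@@H](c1ccc(OC)cc1OC)C(=O)O)[C@H](c1c(OCOC)cc(Br)cc1OC)c1cc(OC)cc(OC)c1
F2 | step 11 | bis-benzylic alcohol with both phenols as methoxymethyl ethers (carbinol centres unassigned) | OC(c1ccc(OC)c(c1OCOC)[C@H](c1cc(OC)cc(OC)c1)C(O)c1ccc(OC)cc1OC)[C@H](c1c(OCOC)cc(Br)cc1OC)c1cc(OC)cc(OC)c1
F3 | step 10 | acyl imidazole of acid 11 | O=C(Cc1ccc(OC)c2c1OC(=O)[C@H](c1ccc(OC)cc1OC)[C@H]2c1cc(OC)cc(OC)c1)n1ccnc1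
F4 | step 13 | octaphenol bromide (20 with all eight methyl ethers cleaved) | Brc1cc(O)c2c(c1)O[C@H](c1ccc(O)c3c1O[C@H](c1ccc(O)cc1O)[C@H]3c1cc(O)cc(O)c1)[C@H]2c1cc(O)cc(O)c1
F5 | step 13 | gnetumontanin B 4-O-acetate on the styryl ring | CC(=O)Oc1ccc(/C=C/c2cc(O)c3c(c2)O[C@H](c2ccc(O)c4c2O[C@H](c2ccc(O)cc2O)[C@H]4c2cc(O)cc(O)c2)[C@H]3c2cc(O)cc(O)c2)cc1
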